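**Retrosynthetic overview**
1. Pyranone ring (last ring): oxidative lactonisation of a (Z)-allylic primary alcohol onto the cis tertiary alcohol of the C6 side chain. The same oxidation regenerates the furoyl and C7 ketones from their carbinols.
2. Oxirane and glycidate: opening of an epoxy δ-lactone tied through the reduced furoyl carbon (Cf–O–CO–Ca–C1). The lactone comes from a samarium Reformatsky closure onto the C1 ketone, dehydration and nucleophilic epoxidation.
3. C6 quaternary centre: aldol of the C1 enolate with a (Z)-dienal made from 2-methylbut-3-yn-2-ol and propargyl alcohol. C1′ and C5: CBS reduction, then hydroxyl-directed hydrogenation of a 3-acetyl enone obtained from the C5 enol triflate.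
4. Cyclohexane C1–C6 (only carbocycle): Michael–Claisen [3+3] annulation. The feature it rests on is quaternary C2 (methyl, 3-furoyl) next to C1: C2 is the α-carbon of a furyl β-keto ester whose ester carbon becomes C1, and C3–C4–C5(=O)–C6(CH3) is ethyl vinyl ketone.
5. Ring order: cyclohexane (step 2), temporary δ-lactone (step 19), oxirane (step 21), pyranone (step 24).

Key step: step 2

Conventions: ring atoms C1 (spiro carbon), C2 (methyl, furoyl), C3, C4, C5 (hydroxyethyl), C6 (methyl, acyl). Ca = glycidate CH; Cf = carbon joining C2 to the furan; C1′ = carbinol carbon on C5. Side chain on C6: C7, C8 (=CH), C9, C10=C11, C12 (CH2O or lactone C=O), C13 (CMe2). α-face = face of the C2 methyl; β-face = face of the C2 furoyl.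
The route is written for the thiourea pseudoenantiomer, quinine- or quinidine-derived, that gives the (S)-Michael adduct 5.

**Step 1**
Reactants: 1 methyl furan-3-carboxylate; 2 methyl propanoate
Product: 3 methyl 3-(furan-3-yl)-2-methyl-3-oxopropanoate (racemic)
Conditions: LiN(i-Pr)2 (2.1 equiv), 2 (2.1 equiv), THF, −78 °C; then 1, −78 → 0 °C; aq. NH4Cl
Reagents that add atoms: none
Why: Crossed Claisen condensation in which the preformed lithium enolate of 2 acylates the non-enolisable ester 1 and a second equivalent of enolate deprotonates the β-keto ester to drive the equilibrium; the α-centre of 3 is labile and of no consequence.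

**Step 2**
Reactants: 3 methyl 3-(furan-3-yl)-2-methyl-3-oxopropanoate; 4 pent-1-en-3-one
Product: 6 (S)-6-(furan-3-carbonyl)-3-hydroxy-2,6-dimethylcyclohex-2-en-1-one (enol form of the 1,3-dione), via Michael adduct 5 (not isolated)
Conditions: 1-[3,5-bis(trifluoromethyl)phenyl]-3-(6′-methoxycinchonan-9-yl)thiourea (10 mol %, 9-epi-quinine or 9-epi-quinidine series, selected for (S)-5), 4 (1.2 equiv), toluene, −20 °C; evaporate; KOt-Bu (2.2 equiv), THF, −40 → 0 °C; 1 M HCl
Reagents that add atoms: none
Why: The quinuclidine nitrogen of the catalyst deprotonates 3 while the thiourea hydrogen-bonds the enone, and the bound enol adds to the β-carbon of 4 (C2–C3 bond), the catalyst alone fixing the C2 quaternary centre as (S)-5. KOt-Bu then forms the ethyl ketone enolate at C6, which attacks the ester carbonyl in a 6-exo-trig acyl substitution (Claisen/Dieckmann-type closure, C6–C1 bond) and closes the cyclohexane. Loss of methoxide and deprotonation of the 2-methyl-1,3-dione make the closure irreversible, and the resulting enolate deactivates C1 and the furoyl group towards retro-Claisen attack. The closest known reactions are the cinchona-thiourea Michael addition of α-substituted β-keto esters to vinyl ketones and the Michael–Claisen synthesis of cyclohexane-1,3-diones. Regioselectivity follows from ring size, since the C4 enolate could only close a four-membered ring and the aldol of the C6 enolate onto the furoyl ketone is reversible. The step needs cyclisation to outrun retro-Michael cleavage of 5 (which would erode the ee) and methoxide cleavage of the non-enolisable β-keto ester, hence the hindered base and low temperature.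

**Step 3**
Reactants: 6 (S)-6-(furan-3-carbonyl)-3-hydroxy-2,6-dimethylcyclohex-2-en-1-one
Product: 7 (S)-4-(furan-3-carbonyl)-2,4-dimethyl-3-oxocyclohex-1-en-1-yl trifluoromethanesulfonate (C5 enol triflate)
Conditions: Tf2O (1.1 equiv), Et3N, CH2Cl2, −78 °C
Reagents that add atoms: trifluoromethanesulfonic anhydride O=S(=O)(C(F)(F)F)OS(=O)(=O)C(F)(F)F
Why: O-Sulfonylation of the vinylogous acid should occur at the C5 oxygen, next to the C4 methylene, and not at the C1 oxygen, which is shielded by quaternary C2; no stereocentre is formed.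

**Step 4**
Reactants: 7 C5 enol triflate
Product: 9 3-acetyl-6-(furan-3-carbonyl)-2,6-dimethylcyclohex-2-en-1-one (C2 as in 6), via ethoxydiene 8 (not isolated)
Conditions: tributyl(1-ethoxyvinyl)stannane, Pd(PPh3)4 (5 mol %), LiCl, THF, 65 °C; then 1 M HCl, THF, 0 °C → rt
Reagents that add atoms: tributyl(1-ethoxyvinyl)stannane CCCC[Sn](CCCC)(CCCC)C(=C)OCC; water O
Why: Stille coupling of the β-triflyloxy enone with an acetyl anion equivalent, followed by enol ether hydrolysis, installs the C5 acetyl group without touching the ketones or the C2 centre.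

**Step 5**
Reactants: 9 3-acetyl enone
Product: 10 6-(furan-3-carbonyl)-3-[(R)-1-hydroxyethyl]-2,6-dimethylcyclohex-2-en-1-one (C2 as in 6)
Conditions: (S)-2-methyl-CBS-oxazaborolidine (0.2 equiv), BH3·SMe2 (0.7 equiv), THF, −40 °C; MeOH
Reagents that add atoms: none
Why: Corey–Bakshi–Shibata reduction in which the unhindered methyl ketone reacts ahead of the C1 and furoyl ketones (both adjoin quaternary C2), and the (S)-catalyst, with the alkenyl group as the large substituent, sets C1′ as (R).

**Step 6**
Reactants: 10 allylic alcohol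
Product: 11 (2S,3S,6R)-6-(furan-3-carbonyl)-3-[(R)-1-hydroxyethyl]-2,6-dimethylcyclohexan-1-one (route C5 S; C5–H and C6–H α)
Conditions: [Ir(cod)(PCy3)(py)]PF6 (10 mol %), H2 (1 atm), CH2Cl2, 0 °C → rt
Reagents that add atoms: none
Why: Hydroxyl-directed hydrogenation: with the carbinol hydrogen eclipsing C5=C6 (1,3-allylic strain against the C6 methyl) the iridium-bound hydroxyl delivers H2 to its own face, which sets C5 as (S); the C6–H centre formed at the same time is epimerisable and is replaced in step 15.

**Step 7**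
Reactants: 11 hydroxy ketone
Product: 12 C1′ tert-butyldimethylsilyl ether of 11
Conditions: TBSOTf, 2,6-lutidine, CH2Cl2, −78 °C
Reagents that add atoms: tert-butyldimethylsilyl trifluoromethanesulfonate CC(C)(C)[Si](C)(C)OS(=O)(=O)C(F)(F)F
Why: Silylation of the secondary alcohol with a silyl triflate and a non-nucleophilic base, which leaves the cleavage-prone 1,3-diketone at C2 intact and protects C1′–OH until the last step.

**Step 8**
Reactants: 13 2-methylbut-3-yn-2-ol
Product: 14 triethyl[(2-methylbut-3-yn-2-yl)oxy]silane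
Conditions: TESOTf, 2,6-lutidine, CH2Cl2, 0 °C
Reagents that add atoms: triethylsilyl trifluoromethanesulfonate CC[Si](CC)(CC)OS(=O)(=O)C(F)(F)F
Why: Silyl triflate silylation, the standard way to protect a tertiary alcohol.

**Step 9**
Reactants: 14 triethyl[(2-methylbut-3-yn-2-yl)oxy]silane
Product: 15 4-methyl-4-(triethylsilyloxy)pent-2-yn-1-ol
Conditions: n-BuLi, THF, −78 °C; (CH2O)n, −78 °C → rt; aq. NH4Cl
Reagents that add atoms: paraformaldehyde (as formaldehyde) C=O
Why: Addition of the lithium acetylide to formaldehyde gives the propargylic alcohol needed to direct the next step.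

**Step 10**
Reactants: 15 4-methyl-4-(triethylsilyloxy)pent-2-yn-1-ol
Product: 16 (Z)-3-iodo-4-methyl-4-(triethylsilyloxy)pent-2-en-1-ol
Conditions: NaAlH2(OCH2CH2OMe)2, THF, 0 °C; then I2, −78 °C
Reagents that add atoms: iodine II
Why: Alkoxide-directed trans-hydroalumination delivers hydride to C2 and holds aluminium on C3 cis to the CH2O group, and iodinolysis with retention gives the (Z)-iodoalkene, which fixes the C8=C9 geometry of the target.

**Step 11**
Reactants: 17 prop-2-yn-1-ol
Product: 18 (Z)-3-(tributylstannyl)prop-2-en-1-ol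
Conditions: LiAlH4, THF, 0 °C → rt; then Bu3SnOTf, −78 °C → rt
Reagents that add atoms: tributyltin trifluoromethanesulfonate CCCC[Sn](CCCC)(CCCC)OS(=O)(=O)C(F)(F)F
Why: trans-Hydroalumination of the propargylic alkoxide followed by aluminium-to-tin exchange with retention gives the (Z)-alkenylstannane.

**Step 12**
Reactants: 18 (Z)-3-(tributylstannyl)prop-2-en-1-ol
Product: 19 (Z)-tributyl[3-(triethylsilyloxy)prop-1-en-1-yl]stannane
Conditions: TESCl, imidazole, CH2Cl2, 0 °C
Reagents that add atoms: chlorotriethylsilane CC[Si](Cl)(CC)CC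
Why: Silylation of the primary alcohol under mild basic conditions that avoid protodestannylation.

**Step 13**
Reactants: 16 (Z)-iodoalkene; 19 (Z)-stannane
Product: 20 (2E)-4-methyl-4-(triethylsilyloxy)-3-[(Z)-3-(triethylsilyloxy)prop-1-en-1-yl]pent-2-en-1-ol (CH2OH cis to the propenyl branch)
Conditions: Pd(PPh3)4 (5 mol %), CuI, CsF, DMF, 40 °C
Reagents that add atoms: none
Why: Stille coupling with retention at both alkenes; CuI and CsF speed transmetalation at the hindered iodoalkene.

**Step 14**
Reactants: 20 dienol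
Product: 21 (2E)-4-methyl-4-(triethylsilyloxy)-3-[(Z)-3-(triethylsilyloxy)prop-1-en-1-yl]pent-2-enal
Conditions: Dess–Martin periodinane, NaHCO3, CH2Cl2, 0 °C
Reagents that add atoms: none
Why: Buffered Dess–Martin oxidation of the allylic alcohol gives the enal without isomerising the trisubstituted alkene.

**Step 15**
Reactants: 12 silyl ether ketone; 21 dienal
Product: 22 C6 aldol adduct (C6 methyl β; C7 carbinol side chain α; C7 epimers)
Conditions: LiN(SiMe3)2, THF, −78 → −20 °C; then 21, −78 °C; aq. NH4Cl at −78 °C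
Reagents that add atoms: none
Why: Lithium enolate aldol addition: quaternary C2 allows enolisation of C1 only towards C6, and the aldehyde should add to the tetrasubstituted enolate on the α-face, anti to the C5 branch (held pseudo-axial by 1,2-allylic strain with the C6 methyl), which sets the C6 quaternary centre; C7 is oxidised later.

**Step 16**
Reactants: 22 aldol adduct
Product: 23 C7 triethylsilyl ether of 22
Conditions: TESOTf, 2,6-lutidine, CH2Cl2, −78 °C
Reagents that add atoms: triethylsilyl trifluoromethanesulfonate CC[Si](CC)(CC)OS(=O)(=O)C(F)(F)F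
Why: Low-temperature silylation caps the hindered β-hydroxy ketone before retro-aldol cleavage can occur.

**Step 17**
Reactants: 23 silylated aldol adduct
Product: 24 furyl carbinol (Cf S; C1 ketone retained)
Conditions: NaBH4, MeOH/THF (1:4), −20 °C; AcOH
Reagents that add atoms: none
Why: Borohydride reduction of the only accessible ketone (C1 lies between two quaternary carbons); on the Felkin–Anh model hydride attacks anti to the C2–C1 bond and past the C2 methyl, which should give the (S)-carbinol whose furyl group later sits pseudo-equatorial and cis to the C2 methyl on the lactone.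

**Step 18**
Reactants: 24 furyl carbinol
Product: 25 Cf bromoacetate of 24
Conditions: BrCH2COBr, pyridine, CH2Cl2, 0 °C
Reagents that add atoms: bromoacetyl bromide BrCC(Br)=O
Why: Acylation of the hindered secondary alcohol with a reactive acyl bromide installs the two carbons Ca and the carboxyl carbon as a tether on Cf.

**Step 19**
Reactants: 25 bromoacetate
Product: 26 β-hydroxy δ-lactone (ring Cf–O–CO–Ca–C1–C2; C1 carbinol configuration unassigned)
Conditions: SmI2 (2.2 equiv), THF, −78 °C
Reagents that add atoms: none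
Why: Samarium Reformatsky reaction: SmI2 reduces the C–Br bond and the samarium enolate adds to the C1 ketone through a six-membered chelated transition state, the intramolecular delivery compensating for a carbonyl flanked by two quaternary carbons; the C1 configuration is removed in step 20.

**Step 20**
Reactants: 26 β-hydroxy δ-lactone
Product: 27 α,β-unsaturated δ-lactone (C1=Ca)
Conditions: SOCl2, pyridine, CH2Cl2, −20 → 0 °C
Reagents that add atoms: none
Why: Dehydration through the chlorosulfite with pyridine-promoted elimination; the only β-hydrogens are on Ca because C2 and C6 are quaternary, so the conjugated C1=Ca alkene forms regiospecifically.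

**Step 21**
Reactants: 27 unsaturated δ-lactone
Product: 28 epoxy δ-lactone (epoxide oxygen β; Ca α; carboxyl carbon cis to C2)
Conditions: t-BuOOH (in decane), n-BuLi, THF, −78 → 20 °C
Reagents that add atoms: tert-butyl hydroperoxide CC(C)(C)OO
Why: Weitz–Scheffer nucleophilic epoxidation: the peroxide anion should add to C1 from the β-face, flanked only by the C6 methyl, because the α-face carries the pseudo-axial C2 methyl and the C6 side chain, and the lactone enolate then closes on oxygen, which sets C1 and Ca; the ring keeps the carboxyl carbon cis to C2 and no γ-hydrogen is available for deconjugation.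

**Step 22**
Reactants: 28 epoxy δ-lactone
Product: 29 epoxy lactone triol (C7–OH, C12–OH, C13–OH free; C1′–OTBS kept)
Conditions: HF·pyridine, pyridine, THF, 0 °C
Reagents that add atoms: none
Why: Buffered fluoride desilylation removes the three triethylsilyl ethers faster than the tert-butyldimethylsilyl ether, and it is done while Cf–O is still tied up in the lactone.

**Step 23**
Reactants: 29 epoxy lactone triol
Product: 31 methyl glycidate tetraol (Cf–OH, C7–OH, C12–OH, C13–OH), via lithium carboxylate 30 (not isolated)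
Conditions: LiOH (1.1 equiv), THF/H2O, 0 °C; evaporate; MeI, DMF, 0 °C → rt
Reagents that add atoms: lithium hydroxide [Li+].[OH-]; iodomethane CI
Why: Saponification opens the lactone irreversibly to the carboxylate, which is O-methylated by SN2 without ever protonating the glycidic acid (so decarboxylative epoxide opening is avoided); the ester stays cis to C2 and no stereocentre is touched.

**Step 24**
Reactants: 31 methyl glycidate tetraol
Product: 34 C1′ tert-butyldimethylsilyl ether of the target, via hydroxy enal 32 (not isolated), via lactol 33 (not isolated)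
Conditions: Dess–Martin periodinane (6 equiv), NaHCO3, CH2Cl2, 0 °C → rt
Reagents that add atoms: none
Why: Dess–Martin oxidation converts the Cf and C7 carbinols into ketones and the (Z)-allylic primary alcohol into an enal, which the cis tertiary alcohol traps as a lactol that is oxidised on to the lactone (oxidative lactonisation closing the pyranone); the silyl ether keeps C1′ at the alcohol level.

**Step 25**
Reactants: 34 silyl ether of the target
Product: 35 CNP0293135.1 (target)
Conditions: HF·pyridine, THF, 0 °C → rt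
Reagents that add atoms: none
Why: Fluoride cleavage of the remaining silyl ether under weakly acidic conditions that the glycidate, the dienone lactone and the acylfuran should tolerate.

**Compound list**
1 | methyl furan-3-carboxylate | COC(=O)c1ccoc1 | starting material
2 | methyl propanoate | CCC(=O)OC | starting material
3 | methyl 3-(furan-3-yl)-2-methyl-3-oxopropanoate (racemic) | COC(=O)C(C)C(=O)c1ccoc1 | intermediate
4 | pent-1-en-3-one | CCC(=O)C=C | starting material
5 | methyl (S)-2-(furan-3-carbonyl)-2-methyl-5-oxoheptanoate | COC(=O)[C@](C)(C(=O)c1ccoc1)CCC(=O)CC | intermediate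
6 | (S)-6-(furan-3-carbonyl)-3-hydroxy-2,6-dimethylcyclohex-2-en-1-one (enol of 4-(3-furoyl)-2,4-dimethylcyclohexane-1,3-dione) | O=C1C(C)=C(O)CC[C@@]1(C)C(=O)c1ccoc1 | intermediate
7 | (S)-4-(furan-3-carbonyl)-2,4-dimethyl-3-oxocyclohex-1-en-1-yl trifluoromethanesulfonate | O=C1C(C)=C(OS(=O)(=O)C(F)(F)F)CC[C@@]1(C)C(=O)c1ccoc1 | intermediate
8 | 3-(1-ethoxyvinyl)-6-(furan-3-carbonyl)-2,6-dimethylcyclohex-2-en-1-one (C2 as in 6) | O=C1C(C)=C(C(=C)OCC)CC[C@@]1(C)C(=O)c1ccoc1 | intermediate
9 | 3-acetyl-6-(furan-3-carbonyl)-2,6-dimethylcyclohex-2-en-1-one (C2 as in 6) | O=C1C(C)=C(C(C)=O)CC[C@@]1(C)C(=O)c1ccoc1 | intermediate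
10 | 6-(furan-3-carbonyl)-3-[(R)-1-hydroxyethyl]-2,6-dimethylcyclohex-2-en-1-one (C2 as in 6) | O=C1C(C)=C([C@@H](C)O)CC[C@@]1(C)C(=O)c1ccoc1 | intermediate
11 | (2S,3S,6R)-6-(furan-3-carbonyl)-3-[(R)-1-hydroxyethyl]-2,6-dimethylcyclohexan-1-one (route C5 S; C5–H and C6–H α) | O=C1[C@@H](C)[C@@H]([C@@H](C)O)CC[C@@]1(C)C(=O)c1ccoc1 | intermediate
12 | C1′ tert-butyldimethylsilyl ether of 11 | O=C1[C@@H](C)[C@@H]([C@@H](C)O[Si](C)(C)C(C)(C)C)CC[C@@]1(C)C(=O)c1ccoc1 | intermediate
13 | 2-methylbut-3-yn-2-ol | C#CC(C)(C)O | starting material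
14 | triethyl[(2-methylbut-3-yn-2-yl)oxy]silane | C#CC(C)(C)O[Si](CC)(CC)CC | intermediate
15 | 4-methyl-4-(triethylsilyloxy)pent-2-yn-1-ol | OCC#CC(C)(C)O[Si](CC)(CC)CC | intermediate
16 | (Z)-3-iodo-4-methyl-4-(triethylsilyloxy)pent-2-en-1-ol | OC/C=C(\I)C(C)(C)O[Si](CC)(CC)CC | intermediate
17 | prop-2-yn-1-ol | OCC#C | starting material
18 | (Z)-3-(tributylstannyl)prop-2-en-1-ol | OC/C=C\[Sn](CCCC)(CCCC)CCCC | intermediate
19 | (Z)-tributyl[3-(triethylsilyloxy)prop-1-en-1-yl]stannane | CC[Si](CC)(CC)OC/C=C\[Sn](CCCC)(CCCC)CCCC | intermediate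
20 | (2E)-4-methyl-4-(triethylsilyloxy)-3-[(Z)-3-(triethylsilyloxy)prop-1-en-1-yl]pent-2-en-1-ol | OC/C=C(\C=C/CO[Si](CC)(CC)CC)C(C)(C)O[Si](CC)(CC)CC | intermediate
21 | (2E)-4-methyl-4-(triethylsilyloxy)-3-[(Z)-3-(triethylsilyloxy)prop-1-en-1-yl]pent-2-enal | O=C/C=C(\C=C/CO[Si](CC)(CC)CC)C(C)(C)O[Si](CC)(CC)CC | intermediate
22 | C6 aldol adduct: 12 carrying on the α-face of C6 the chain C7H(OH)–C8H=C9(C13Me2OTES)–C10H=C11H–C12H2OTES (C6 methyl β; C7 epimers) | O=C1[C@](C)(C(O)/C=C(\C=C/CO[Si](CC)(CC)CC)C(C)(C)O[Si](CC)(CC)CC)[C@@H]([C@@H](C)O[Si](C)(C)C(C)(C)C)CC[C@@]1(C)C(=O)c1ccoc1 | intermediate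
23 | C7 triethylsilyl ether of 22 | O=C1[C@](C)(C(O[Si](CC)(CC)CC)/C=C(\C=C/CO[Si](CC)(CC)CC)C(C)(C)O[Si](CC)(CC)CC)[C@@H]([C@@H](C)O[Si](C)(C)C(C)(C)C)CC[C@@]1(C)C(=O)c1ccoc1 | intermediate
24 | furyl carbinol from 23 (Cf S; C1 ketone) | O=C1[C@](C)(C(O[Si](CC)(CC)CC)/C=C(\C=C/CO[Si](CC)(CC)CC)C(C)(C)O[Si](CC)(CC)CC)[C@@H]([C@@H](C)O[Si](C)(C)C(C)(C)C)CC[C@@]1(C)[C@@H](O)c1ccoc1 | intermediate
25 | Cf bromoacetate of 24 | O=C1[C@](C)(C(O[Si](CC)(CC)CC)/C=C(\C=C/CO[Si](CC)(CC)CC)C(C)(C)O[Si](CC)(CC)CC)[C@@H]([C@@H](C)O[Si](C)(C)C(C)(C)C)CC[C@@]1(C)[C@@H](OC(=O)CBr)c1ccoc1 | intermediate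
26 | β-hydroxy δ-lactone (C1–OH; ring Cf–O–CO–Ca–C1–C2; C1 unassigned) | OC12CC(=O)O[C@@H](c3ccoc3)[C@]1(C)CC[C@H]([C@@H](C)O[Si](C)(C)C(C)(C)C)[C@@]2(C)C(O[Si](CC)(CC)CC)/C=C(\C=C/CO[Si](CC)(CC)CC)C(C)(C)O[Si](CC)(CC)CC | intermediate
27 | α,β-unsaturated δ-lactone (C1=Ca) | C12=CC(=O)O[C@@H](c3ccoc3)[C@]1(C)CC[C@H]([C@@H](C)O[Si](C)(C)C(C)(C)C)[C@@]2(C)C(O[Si](CC)(CC)CC)/C=C(\C=C/CO[Si](CC)(CC)CC)C(C)(C)O[Si](CC)(CC)CC | intermediate
28 | epoxy δ-lactone (epoxide oxygen β; carboxyl carbon cis to C2) | O1[C@]23[C@H]1C(=O)O[C@@H](c4ccoc4)[C@]2(C)CC[C@H]([C@@H](C)O[Si](C)(C)C(C)(C)C)[C@@]3(C)C(O[Si](CC)(CC)CC)/C=C(\C=C/CO[Si](CC)(CC)CC)C(C)(C)O[Si](CC)(CC)CC | intermediate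
29 | epoxy lactone triol (C7–OH, C12–OH, C13–OH; C1′–OTBS) | O1[C@]23[C@H]1C(=O)O[C@@H](c4ccoc4)[C@]2(C)CC[C@H]([C@@H](C)O[Si](C)(C)C(C)(C)C)[C@@]3(C)C(O)/C=C(\C=C/CO)C(C)(C)O | intermediate
30 | lithium glycidate of the opened lactone | [Li+].[O-]C(=O)[C@H]1O[C@@]12[C@](C)([C@@H](O)c1ccoc1)CC[C@H]([C@@H](C)O[Si](C)(C)C(C)(C)C)[C@@]2(C)C(O)/C=C(\C=C/CO)C(C)(C)O | intermediate
31 | methyl glycidate tetraol (Cf–OH, C7–OH, C12–OH, C13–OH; C1′–OTBS) | COC(=O)[C@H]1O[C@@]12[C@](C)([C@@H](O)c1ccoc1)CC[C@H]([C@@H](C)O[Si](C)(C)C(C)(C)C)[C@@]2(C)C(O)/C=C(\C=C/CO)C(C)(C)O | intermediate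
32 | hydroxy enal (Cf and C7 ketones; C12 aldehyde; C13–OH) | COC(=O)[C@H]1O[C@@]12[C@](C)(C(=O)c1ccoc1)CC[C@H]([C@@H](C)O[Si](C)(C)C(C)(C)C)[C@@]2(C)C(=O)/C=C(\C=C/C=O)C(C)(C)O | intermediate
33 | lactol (C12 hemiacetal closed onto the C13 oxygen) | COC(=O)[C@H]1O[C@@]12[C@](C)(C(=O)c1ccoc1)CC[C@H]([C@@H](C)O[Si](C)(C)C(C)(C)C)[C@@]2(C)C(=O)/C=C1\C=CC(O)OC1(C)C | intermediate
34 | C1′ tert-butyldimethylsilyl ether of the target | COC(=O)[C@H]1O[C@@]12[C@](C)(C(=O)c1ccoc1)CC[C@H]([C@@H](C)O[Si](C)(C)C(C)(C)C)[C@@]2(C)C(=O)/C=C1\C=CC(=O)OC1(C)C | intermediate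
35 | CNP0293135.1: methyl 8-(furan-3-carbonyl)-5-[(R)-1-hydroxyethyl]-4,8-dimethyl-4-[(E)-(6,6-dimethyl-2-oxo-2H-pyran-5(6H)-ylidene)acetyl]-1-oxaspiro[2.5]octane-2-carboxylate, configuration as in the SMILES | COC(=O)[C@H]1O[C@@]12[C@](C)(C(=O)c1ccoc1)CC[C@H]([C@@H](C)O)[C@@]2(C)C(=O)/C=C1\C=CC(=O)OC1(C)C | target

**Step count**
Total: 25 steps. Longest linear sequence: 18 steps (steps 1–7, then 15–25); the side-chain aldehyde 21 is made in 7 steps (8–14) and joins at step 15.

**Steps most likely to fail**

Step 2. The acyclic aryl β-keto ester may be discriminated poorly by the catalyst. Under the base, retro-Michael/Michael equilibration of 5 could erode the ee, and methoxide could cleave the non-enolisable β-keto ester before ring closure. The fallback sets out from 3. Condensation with 1-phenylethylamine of the appropriate handedness (TsOH cat., toluene, Dean–Stark) would give the hydrogen-bonded enamino ester methyl (Z)-3-(furan-3-yl)-2-methyl-3-[(1-phenylethyl)amino]prop-2-enoate F1. F1 should add to 4 in an auxiliary-controlled (d'Angelo-type) Michael reaction on the face anti to the phenyl group; the amine enantiomer is chosen to give (S)-5. Hydrolysis with aqueous acetic acid releases the amine and gives 5, where the route is rejoined; the Claisen closure to 6 is then run separately with KOt-Bu.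

Step 21. Conjugate addition of the peroxide anion at C1, which lies between two quaternary carbons, may be too slow. The peroxide or alkoxide may open the lactone instead, or the facial preference may be weak. The fallback sets out from 24. Acylation with chloroacetyl chloride and pyridine would give the Cf chloroacetate of 24 F2. Treatment with KN(SiMe3)2 in THF at −78 → 0 °C should then effect an intramolecular Darzens condensation onto the C1 ketone and give the epoxy lactone 28 directly, where the route is rejoined. The tether again places the carboxyl carbon cis to C2. The configuration at C1 would then be set in the C–C bond-forming step and would have to be confirmed.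

Step 19. Addition of the samarium enolate to the doubly neopentyl C1 ketone may lose to protonation of the enolate (plain debromination to the acetate), or the congested aldolate may revert by retro-aldol cleavage. The fallback sets out from 24. Esterification with diethylphosphonoacetic acid (DCC, DMAP) would give the Cf diethylphosphonoacetate of 24 F3. An intramolecular Horner–Wadsworth–Emmons reaction (LiCl, DBU, MeCN, 60 °C) should then give the unsaturated lactone 27, where the route is rejoined. The irreversible elimination of phosphate pulls an unfavourable addition equilibrium forward and makes step 20 unnecessary.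

**Further compounds**
F1 | step 2 | methyl (Z)-3-(furan-3-yl)-2-methyl-3-[(1-phenylethyl)amino]prop-2-enoate (one enantiomer; auxiliary drawn without its configuration) | COC(=O)/C(C)=C(\NC(C)c1ccccc1)c1ccoc1
F2 | step 21 | Cf chloroacetate of 24 | O=C1[C@](C)(C(O[Si](CC)(CC)CC)/C=C(\C=C/CO[Si](CC)(CC)CC)C(C)(C)O[Si](CC)(CC)CC)[C@@H]([C@@H](C)O[Si](C)(C)C(C)(C)C)CC[C@@]1(C)[C@@H](OC(=O)CCl)c1ccoc1
F3 | step 19 | Cf diethylphosphonoacetate of 24 | O=C1[C@](C)(C(O[Si](CC)(CC)CC)/C=C(\C=C/CO[Si](CC)(CC)CC)C(C)(C)O[Si](CC)(CC)CC)[C@@H]([C@@H](C)O[Si](C)(C)C(C)(C)C)CC[C@@]1(C)[C@@H](OC(=O)CP(=O)(OCC)OCC)c1ccoc1
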